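# Design of a total synthesis of 15-keto-PGF2α by rhodium-catalysed enyne cycloisomerisation (C8–C12)

## The problem

15-Keto-PGF2α (25) is a cyclopentane with four contiguous stereocentres (C8, C9, C11, C12; prostanoid numbering) and two chains. The upper chain C1–C7 carries a Z-C5=C6 alkene and a free acid; the lower chain C13–C20 carries an E-enone (C13=C14–C15=O). The hydroxyls at C9 and C11 are cis to each other and to the upper chain, and the lower chain on C12 is trans to all three. C11 can therefore steer C12 (trans), C12 can steer C8 (trans, the favoured 2,3-relationship in a cyclopentanone), and C8 can steer a hydride to C9 (cis). Only one stereocentre has to be bought, provided a C9 ketone is present when C8 and C9 are set.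

The enone is a Michael acceptor and would not survive the hydride, ylide and fluoride steps needed elsewhere, so C15 must travel as a ketal and be unmasked last. The 9-oxo-11-oxy stage loses O11 under base, and the Z-alkene forbids late hydrogenation.

The feature that opens the key step is this: C12 bears an E-alkene whose far carbon C14 is a methylene next to C15, and C8 lies between the C9 carbonyl carbon and C7. The ring bond C8–C12 is exactly the bond an intramolecular ene-type union of a C7≡C8 ynone with a Z-C12=C13 alkene would form, with a C14 hydrogen moving to C7.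

## Retrosynthesis

**C15 unmasking.** The target 25 is traced to the 15-dioxolane acid 24. No skeletal bond is cut. The enone then appears only in the last step and never meets a hydride, an ylide or fluoride. The forward step needs only mild aqueous acid, which an allylic ketal accepts readily.

**C5=C6.** Acid 24 is cut at the Z-alkene into the bicyclic lactol 20 and the ylide 23 from the commercial phosphonium salt 22. This Wittig reaction sets the Z geometry and brings in the acid unprotected. The neighbouring option, a C6–C7 cut with a Z-alkenyl copper reagent, would need an ortho-ester-masked alkenyl iodide made in several steps and would force C7 to be a bare methylene before ring closure (see the key cut). Lactol 20 is seven carbons smaller than 24 and has no alkene geometry to control in the upper half.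

**Oxidation-level adjustments around the ring.** Lactol 20 comes from lactone 21, which comes from triol 19 by selective oxidation of the primary C6 alcohol and capture by the 9α-hydroxyl. Triol 19 comes from bis-silyl ether 18, and 18 from ketone 17 by hydride delivery anti to the C8 chain. Ketone 17 comes from the alkylidene ketone 16 by conjugate reduction. No carbon–carbon bond is cut in this stretch; it relays stereochemistry from C12 to C8 to C9.

**Key cut, C8–C12.** Enone 16 is opened to the acyclic Z-enynone 15 by reversing a 1,6-enyne cycloisomerisation: C8–C12 is cut, the hydrogen on C7 is returned to C14, and the E-C13=C14 alkene becomes the Z-C12=C13 alkene. This cut removes the ring and the C12 stereocentre in one step, leaving a chain with a single stereocentre (C11). Cuts at C9–C10 or C11–C12 would not exploit the 1,4-diene pattern C7=C8–C12–C13=C14 that the ene reaction writes directly.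

Leaving C7 as a terminal C–H was weighed and set aside. Cationic monovalent rhodium–bisphosphine catalysts tend to divert terminal alkynes into alkynyl- or vinylidene-metal species and cyclotrimers. C7 therefore carries C6 as a silyloxymethyl group, which is a spectator in the ring closure and later becomes the lactol carbon. The forward reaction must give 11,12-trans selectivity, E geometry at C13=C14, and hydrogen transfer only from C14.

**C8–C9.** Ynone 15 is cut at the acyl–alkyne bond into the N-methoxy-N-methylamide 12 and the lithium acetylide 14 from commercial silyl propargyl ether 13. The amide stops the addition at the ketone stage and is already present from the lactone opening.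

**C12=C13.** Amide 12 is cut at the Z-alkene into the α-silyloxy aldehyde 10 and the ylide 11 from phosphonium salt 6. A non-stabilised ylide gives the Z geometry that the key step requires. The dioxolane two carbons from phosphorus cannot be expelled and carries C15 in its final oxidation state.

**Starting materials.** Aldehyde 10 comes from the hydroxy amide 9 and so from (R)-3-hydroxy-γ-butyrolactone 7 via its silyl ether 8. This is the reduced (R)-malate C4 unit in which the two ends are already differentiated, and its C3 becomes C11. Salt 6 comes from chloro ketal 4, chloro ketone 3, hexanoyl chloride 1 and ethylene 2.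

## Roads not taken

**Alternative 1:** The ring is cut at C8–C9 and C11=C12 into two molecules of succinaldehyde A2. In the forward direction an amino-acid enamine aldol followed by an ammonium-salt aldol condensation gives the bicyclic enal lactol A1. The lower chain would then be added to C12 as an alkenyl copper reagent, C11 revealed as a ketone by cleaving the resulting enol ether, the ketone reduced, and the same lactol Wittig reaction used as in step 15.
- Merits: the lactol for the upper chain, the C8/C9 relationship and a handle at C12 all come from a four-carbon dialdehyde in one operation, and the sequence to a PGF skeleton is about half as long as the one proposed here.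
- Weak points for this target: the dimerisation competes with oligomerisation of A2, so the first step has poor mass throughput. One carbon is added and then cut off again. The C11 carbonyl must be generated oxidatively while the C13=C14 alkene is present. The C15 ketone would still have to ride as a ketal on the alkenyl metal.
- Comparison: in step count this road is clearly better. The chosen plan has to set against that a catalytic, atom-neutral ring closure that installs the whole lower chain, its E-alkene and C12 together from a bought stereocentre, and the absence of any oxidative cleavage next to an alkene.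

**Alternative 2:** The ring is cut at C8–C9, together with the O–C7 bond, by reversing an intramolecular nitrile oxide cycloaddition onto a vinyl group on C12. The forward step gives the fused isoxazoline A3, a masked 9-oxo-7-hydroxy unit.
- Merits: the ring closure is a dependable, metal-free reaction. C9 arrives as a latent ketone. After unmasking C13 as an aldehyde, a Horner–Wadsworth–Emmons reaction would give the 15-keto enone directly, which suits this target.
- Weak points: two stereocentres (C11 and C12) must be set in the open chain before cyclisation, against one here. The C8 centre it creates is lost again if C7 is turned into an electrophile. Neither chain is present after ring formation: C7 must be converted from an alcohol into a carbon–carbon bond to C6, and C13 must be deprotected, oxidised and olefinated while a base-sensitive β-oxy ketone is in the ring. The enone would then have to coexist with the C9 reduction.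
- Comparison: this road is safer at the ring-forming step. The chosen plan is shorter after the ring is closed and never exposes the enone to a hydride.

**Alternative 3:** The ring is cut at C8–C12 and C9–C10. An enamine of A2 adds to the nitroalkene A5 (Michael) and the nitronate closes on the second aldehyde (Henry), giving the nitro aldehyde A4.
- Merits: the cyclopentane, the trans C8/C12 relationship and a C13 aldehyde are obtained catalytically in one pot from very simple materials. The formyl group could take a Horner–Wadsworth–Emmons reagent to give the enone of this target at once.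
- Weak points: the oxygen pattern is misplaced. The nitro carbon must become the C9 carbinol, and the hydroxyl at C10 must be removed and reinstalled at C11, which normally goes through a ring enone and a nucleophilic epoxidation. The 15-keto enone would compete in that epoxidation and in the later C9 reduction, so the enone would have to be introduced late or masked, eroding the brevity. The stub on C8 still needs the same oxidation and Wittig steps as here.
- Comparison: it reaches a ring faster than the chosen plan. The chosen plan places O9 and O11 correctly from the start and carries C15 masked through all redox steps.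

Key step: step 9

## Route

Assumption: (R)-BINAP is taken as the ligand enantiomer whose facial preference matches the substrate-controlled 11,12-trans closure of 15; if the reverse holds, (S)-BINAP is used with no other change.

**Step 1**
Reactants: 1 hexanoyl chloride; 2 ethylene
Product: 3 1-chlorooctan-3-one
Conditions: AlCl3 (1.1 equiv), CH2Cl2, ethylene (1 atm), 0 °C to rt; ice/aq. HCl
Reagents that add atoms: none
Why: Friedel–Crafts-type acylation of ethylene: the acylium ion adds to the alkene and chloride from AlCl4− captures the β-cation, so the β-chloroethyl ketone forms without a second acylation.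

**Step 2**
Reactants: 3 1-chlorooctan-3-one
Product: 4 2-(2-chloroethyl)-2-pentyl-1,3-dioxolane
Conditions: HOCH2CH2OH, p-TsOH (cat.), benzene, reflux (Dean–Stark)
Reagents that add atoms: ethylene glycol, OCCO
Why: Acid-catalysed ketalisation with azeotropic removal of water; the ketone is masked before any base is used, which would otherwise eliminate HCl to the enone.

**Step 3**
Reactants: 4 2-(2-chloroethyl)-2-pentyl-1,3-dioxolane
Product: 6 [2-(2-pentyl-1,3-dioxolan-2-yl)ethyl]triphenylphosphonium iodide, via 2-(2-iodoethyl)-2-pentyl-1,3-dioxolane 5 (not isolated)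
Conditions: NaI (1.5 equiv), PPh3 (1.2 equiv), MeCN, reflux
Reagents that add atoms: triphenylphosphine, c1ccc(cc1)P(c1ccccc1)c1ccccc1; sodium iodide, [Na+].[I-]
Why: Finkelstein exchange gives the more reactive primary iodide in the flask, which quaternises the phosphine by SN2; the ketal is inert under these neutral conditions.

**Step 4**
Reactants: 7 (R)-4-hydroxydihydrofuran-2(3H)-one [(R)-3-hydroxy-γ-butyrolactone]
Product: 8 (R)-4-[(tert-butyldimethylsilyl)oxy]dihydrofuran-2(3H)-one
Conditions: TBSCl, imidazole, DMF, rt
Reagents that add atoms: tert-butyldimethylsilyl chloride, CC(C)(C)[Si](C)(C)Cl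
Why: Standard silylation of a secondary alcohol; imidazole is too weak a base to cause β-elimination in the lactone.

**Step 5**
Reactants: 8 (R)-4-[(tert-butyldimethylsilyl)oxy]dihydrofuran-2(3H)-one
Product: 9 (3R)-3-[(tert-butyldimethylsilyl)oxy]-4-hydroxy-N-methoxy-N-methylbutanamide
Conditions: MeNH(OMe)·HCl (3 equiv), AlMe3 (3 equiv), CH2Cl2, 0 °C to rt; aq. potassium sodium tartrate
Reagents that add atoms: N,O-dimethylhydroxylamine hydrochloride, CNOC.Cl
Why: Aminolysis of a lactone by the aluminium amide formed from AlMe3 and the amine salt; the weakly nucleophilic aluminium alkoxide should not promote 1,2-silyl migration, and crude 9 is oxidised at once to forestall relactonisation.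

**Step 6**
Reactants: 9 (3R)-3-[(tert-butyldimethylsilyl)oxy]-4-hydroxy-N-methoxy-N-methylbutanamide
Product: 10 (3R)-3-[(tert-butyldimethylsilyl)oxy]-N-methoxy-N-methyl-4-oxobutanamide
Conditions: Dess–Martin periodinane, CH2Cl2, 0 °C to rt
Reagents that add atoms: none
Why: Dess–Martin oxidation of a primary alcohol under neutral conditions that do not enolise the α-silyloxy aldehyde; the aldehyde is used crude.

**Step 7**
Reactants: 6 [2-(2-pentyl-1,3-dioxolan-2-yl)ethyl]triphenylphosphonium iodide; 10 (3R)-3-[(tert-butyldimethylsilyl)oxy]-N-methoxy-N-methyl-4-oxobutanamide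
Product: 12 (3R,4Z)-3-[(tert-butyldimethylsilyl)oxy]-N-methoxy-N-methyl-6-(2-pentyl-1,3-dioxolan-2-yl)hex-4-enamide, via phosphonium ylide 11 (not isolated)
Conditions: 6, NaN(SiMe3)2, THF, −78 to 0 °C; then 10, −78 °C to rt
Reagents that add atoms: none
Why: Wittig olefination with a non-stabilised ylide under lithium-free conditions is kinetically Z-selective; at −78 °C the aldehyde reacts far faster than the amide, and the C11 stereocentre is not enolised.

**Step 8**
Reactants: 12 (3R,4Z)-3-[(tert-butyldimethylsilyl)oxy]-N-methoxy-N-methyl-6-(2-pentyl-1,3-dioxolan-2-yl)hex-4-enamide; 13 tert-butyldimethyl(prop-2-yn-1-yloxy)silane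
Product: 15 (6R,7Z)-1,6-bis[(tert-butyldimethylsilyl)oxy]-9-(2-pentyl-1,3-dioxolan-2-yl)non-7-en-2-yn-4-one, via lithium acetylide 14 (not isolated)
Conditions: 13, n-BuLi, THF, −78 °C; then 12, −78 to −20 °C; AcOH quench at −78 °C
Reagents that add atoms: none
Why: Acylation of a lithium acetylide by an N-methoxy-N-methylamide; the chelated tetrahedral intermediate stops the reaction at the ketone, and the cold acidic quench removes the liberated amine before it can add to the ynone.

**Step 9**
Reactants: 15 (6R,7Z)-1,6-bis[(tert-butyldimethylsilyl)oxy]-9-(2-pentyl-1,3-dioxolan-2-yl)non-7-en-2-yn-4-one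
Product: 16 (2Z,3R,4R)-4-[(tert-butyldimethylsilyl)oxy]-2-{2-[(tert-butyldimethylsilyl)oxy]ethylidene}-3-[(E)-2-(2-pentyl-1,3-dioxolan-2-yl)ethenyl]cyclopentan-1-one
Conditions: [Rh(cod)Cl]2 (5 mol%), (R)-BINAP (11 mol%), AgSbF6 (20 mol%), ClCH2CH2Cl, rt
Reagents that add atoms: none
Why: Cationic [Rh((R)-BINAP)]SbF6, freed of chloride by AgSbF6, binds the alkyne and the Z-alkene of 15 and undergoes oxidative cyclisation from monovalent to trivalent rhodium, giving a rhodacyclopentene in which C8–C12 is formed; syn β-hydride elimination of a C14 hydrogen and C7–H reductive elimination release the 1,4-diene 16. This is an Alder-ene type cycloisomerisation of a 1,6-enyne, and the closest known cases are Z-allyl 1,6-enynes whose internal alkyne is conjugated to an ester or amide carbonyl under the same catalyst. The cyclopentanone closes in the exo mode at both π-bonds (5-exo-dig at the alkyne, 5-exo-trig at the alkene). C12 is the only new stereocentre: allylic 1,3-strain in the Z-alkene holds the C11 hydrogen in the alkene plane, so the tether reaches C12 from the face opposite the silyloxy group and C13 ends up trans to O11, and the ligand enantiomer is chosen to reinforce this bias. The step needs the metallacycle pathway to win, which the internal alkyne secures because C7 has no C–H that could give alkynyl- or vinylidene-rhodium species. It needs β-hydride elimination from C14 only, which holds because the C12 hydrogen lies inside the metallacycle while the Z geometry places the C14 hydrogens next to the metal. The same Z geometry dictates the E-C13=C14 alkene, and delivery of hydrogen to C7 with retention makes the ethylidene Z, which step 10 erases.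

**Step 10**
Reactants: 16 (2Z,3R,4R)-4-[(tert-butyldimethylsilyl)oxy]-2-{2-[(tert-butyldimethylsilyl)oxy]ethylidene}-3-[(E)-2-(2-pentyl-1,3-dioxolan-2-yl)ethenyl]cyclopentan-1-one
Product: 17 (2R,3R,4R)-4-[(tert-butyldimethylsilyl)oxy]-2-{2-[(tert-butyldimethylsilyl)oxy]ethyl}-3-[(E)-2-(2-pentyl-1,3-dioxolan-2-yl)ethenyl]cyclopentan-1-one
Conditions: [(Ph3P)CuH]6 (0.4 equiv), H2O (10 equiv), toluene, rt; then KOAc, MeOH, rt if the C8 epimer is present
Reagents that add atoms: none
Why: Copper hydride conjugate reduction of the enone leaves the isolated alkene, the ketal and the ketone untouched, and the copper enolate is formed only toward C8, so the C11 silyloxy group cannot be eliminated. Protonation at C8 should give the 8,12-trans ketone, as the same enolate type does in conjugate additions to 2-alkyl-4-silyloxycyclopentenones; the centre stays epimerisable, so a mild acetate equilibration can complete the conversion.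

**Step 11**
Reactants: 17 (2R,3R,4R)-4-[(tert-butyldimethylsilyl)oxy]-2-{2-[(tert-butyldimethylsilyl)oxy]ethyl}-3-[(E)-2-(2-pentyl-1,3-dioxolan-2-yl)ethenyl]cyclopentan-1-one
Product: 18 (1S,2R,3R,4R)-4-[(tert-butyldimethylsilyl)oxy]-2-{2-[(tert-butyldimethylsilyl)oxy]ethyl}-3-[(E)-2-(2-pentyl-1,3-dioxolan-2-yl)ethenyl]cyclopentan-1-ol
Conditions: LiBH(s-Bu)3, THF, −78 °C; then H2O
Reagents that add atoms: none
Why: The bulky trialkylborohydride attacks C9 from the face opposite the adjacent C8 chain and gives the 9α-alcohol cis to that chain, as established for 11-silyloxy-9-oxo prostanoids.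

**Step 12**
Reactants: 18 (1S,2R,3R,4R)-4-[(tert-butyldimethylsilyl)oxy]-2-{2-[(tert-butyldimethylsilyl)oxy]ethyl}-3-[(E)-2-(2-pentyl-1,3-dioxolan-2-yl)ethenyl]cyclopentan-1-ol
Product: 19 (1R,3S,4R,5R)-4-(2-hydroxyethyl)-5-[(E)-2-(2-pentyl-1,3-dioxolan-2-yl)ethenyl]cyclopentane-1,3-diol
Conditions: Bu4NF (3 equiv), THF, 0 °C to rt
Reagents that add atoms: none
Why: Fluoride cleavage of both silyl ethers; nothing in 18 is base-sensitive and the ketal is untouched.

**Step 13**
Reactants: 19 (1R,3S,4R,5R)-4-(2-hydroxyethyl)-5-[(E)-2-(2-pentyl-1,3-dioxolan-2-yl)ethenyl]cyclopentane-1,3-diol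
Product: 21 (3aR,4R,5R,6aS)-5-hydroxy-4-[(E)-2-(2-pentyl-1,3-dioxolan-2-yl)ethenyl]hexahydro-2H-cyclopenta[b]furan-2-one, via lactol 20 (not isolated)
Conditions: TEMPO (0.2 equiv), PhI(OAc)2 (2.5 equiv), CH2Cl2, rt
Reagents that add atoms: none
Why: Oxoammonium oxidation is selective for the primary alcohol; the aldehyde is trapped by the cis 9α-hydroxyl as lactol 20, which is oxidised on to the γ-lactone, while the secondary 11-hydroxyl reacts much more slowly.

**Step 14**
Reactants: 21 (3aR,4R,5R,6aS)-5-hydroxy-4-[(E)-2-(2-pentyl-1,3-dioxolan-2-yl)ethenyl]hexahydro-2H-cyclopenta[b]furan-2-one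
Product: 20 (3aR,4R,5R,6aS)-4-[(E)-2-(2-pentyl-1,3-dioxolan-2-yl)ethenyl]hexahydro-2H-cyclopenta[b]furan-2,5-diol (lactol anomers)
Conditions: i-Bu2AlH (3.5 equiv), CH2Cl2, −78 °C; aq. potassium sodium tartrate
Reagents that add atoms: none
Why: Partial reduction of a γ-lactone at low temperature stops at the aluminium hemiacetal; the extra equivalents serve the free hydroxyl.

**Step 15**
Reactants: 20 (3aR,4R,5R,6aS)-4-[(E)-2-(2-pentyl-1,3-dioxolan-2-yl)ethenyl]hexahydro-2H-cyclopenta[b]furan-2,5-diol; 22 (4-carboxybutyl)triphenylphosphonium bromide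
Product: 24 (5Z)-7-{(1R,2R,3R,5S)-3,5-dihydroxy-2-[(E)-2-(2-pentyl-1,3-dioxolan-2-yl)ethenyl]cyclopentyl}hept-5-enoic acid, via carboxylate ylide 23 (not isolated)
Conditions: 22 (5 equiv), KOt-Bu (10 equiv), THF, 0 °C; then 20, 0 °C to rt; aq. citric acid to pH 5
Reagents that add atoms: none
Why: Wittig olefination of the lactol, which is in equilibrium with its hydroxy aldehyde, with the non-stabilised carboxylate ylide is the standard way to the 5Z alkene of prostaglandins; excess ylide accommodates the free hydroxyls.

**Step 16**
Reactants: 24 (5Z)-7-{(1R,2R,3R,5S)-3,5-dihydroxy-2-[(E)-2-(2-pentyl-1,3-dioxolan-2-yl)ethenyl]cyclopentyl}hept-5-enoic acid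
Product: 25 15-keto-PGF2α, (5Z)-7-{(1R,2R,3R,5S)-3,5-dihydroxy-2-[(E)-3-oxooct-1-enyl]cyclopentyl}hept-5-enoic acid
Conditions: 1 M aq. HCl/THF (1:4), 0 °C to rt
Reagents that add atoms: water, O
Why: Acid hydrolysis of an allylic ketal, which ionises easily to a conjugated oxocarbenium ion; PGF-type diols do not dehydrate under these conditions, and the enone appears only here.

## Compound list

1 | hexanoyl chloride | CCCCCC(=O)Cl | starting material
2 | ethylene | C=C | starting material
3 | 1-chlorooctan-3-one | CCCCCC(=O)CCCl | intermediate
4 | 2-(2-chloroethyl)-2-pentyl-1,3-dioxolane | CCCCCC1(CCCl)OCCO1 | intermediate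
5 | 2-(2-iodoethyl)-2-pentyl-1,3-dioxolane | CCCCCC1(CCI)OCCO1 | intermediate
6 | [2-(2-pentyl-1,3-dioxolan-2-yl)ethyl]triphenylphosphonium iodide | CCCCCC1(CC[P+](c2ccccc2)(c2ccccc2)c2ccccc2)OCCO1.[I-] | intermediate
7 | (R)-4-hydroxydihydrofuran-2(3H)-one | O=C1C[C@@H](O)CO1 | starting material
8 | (R)-4-[(tert-butyldimethylsilyl)oxy]dihydrofuran-2(3H)-one | O=C1C[C@@H](O[Si](C)(C)C(C)(C)C)CO1 | intermediate
9 | (3R)-3-[(tert-butyldimethylsilyl)oxy]-4-hydroxy-N-methoxy-N-methylbutanamide | CON(C)C(=O)C[C@@H](O[Si](C)(C)C(C)(C)C)CO | intermediate
10 | (3R)-3-[(tert-butyldimethylsilyl)oxy]-N-methoxy-N-methyl-4-oxobutanamide | CON(C)C(=O)C[C@@H](O[Si](C)(C)C(C)(C)C)C=O | intermediate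
11 | [2-(2-pentyl-1,3-dioxolan-2-yl)ethylidene]triphenylphosphorane | CCCCCC1(CC=P(c2ccccc2)(c2ccccc2)c2ccccc2)OCCO1 | intermediate
12 | (3R,4Z)-3-[(tert-butyldimethylsilyl)oxy]-N-methoxy-N-methyl-6-(2-pentyl-1,3-dioxolan-2-yl)hex-4-enamide | CON(C)C(=O)C[C@@H](O[Si](C)(C)C(C)(C)C)/C=C\CC1(CCCCC)OCCO1 | intermediate
13 | tert-butyldimethyl(prop-2-yn-1-yloxy)silane | C#CCO[Si](C)(C)C(C)(C)C | starting material
14 | lithium 3-[(tert-butyldimethylsilyl)oxy]prop-1-yn-1-ide | [Li]C#CCO[Si](C)(C)C(C)(C)C | intermediate
15 | (6R,7Z)-1,6-bis[(tert-butyldimethylsilyl)oxy]-9-(2-pentyl-1,3-dioxolan-2-yl)non-7-en-2-yn-4-one | CC(C)(C)[Si](C)(C)OCC#CC(=O)C[C@@H](O[Si](C)(C)C(C)(C)C)/C=C\CC1(CCCCC)OCCO1 | intermediate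
16 | (2Z,3R,4R)-4-[(tert-butyldimethylsilyl)oxy]-2-{2-[(tert-butyldimethylsilyl)oxy]ethylidene}-3-[(E)-2-(2-pentyl-1,3-dioxolan-2-yl)ethenyl]cyclopentan-1-one | CCCCCC2(OCCO2)/C=C/[C@@H]1/C(=C/CO[Si](C)(C)C(C)(C)C)C(=O)C[C@H]1O[Si](C)(C)C(C)(C)C | intermediate
17 | (2R,3R,4R)-4-[(tert-butyldimethylsilyl)oxy]-2-{2-[(tert-butyldimethylsilyl)oxy]ethyl}-3-[(E)-2-(2-pentyl-1,3-dioxolan-2-yl)ethenyl]cyclopentan-1-one | CCCCCC2(OCCO2)/C=C/[C@@H]1[C@@H](CCO[Si](C)(C)C(C)(C)C)C(=O)C[C@H]1O[Si](C)(C)C(C)(C)C | intermediate
18 | (1S,2R,3R,4R)-4-[(tert-butyldimethylsilyl)oxy]-2-{2-[(tert-butyldimethylsilyl)oxy]ethyl}-3-[(E)-2-(2-pentyl-1,3-dioxolan-2-yl)ethenyl]cyclopentan-1-ol | CCCCCC2(OCCO2)/C=C/[C@@H]1[C@@H](CCO[Si](C)(C)C(C)(C)C)[C@@H](O)C[C@H]1O[Si](C)(C)C(C)(C)C | intermediate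
19 | (1R,3S,4R,5R)-4-(2-hydroxyethyl)-5-[(E)-2-(2-pentyl-1,3-dioxolan-2-yl)ethenyl]cyclopentane-1,3-diol | CCCCCC2(OCCO2)/C=C/[C@@H]1[C@@H](CCO)[C@@H](O)C[C@H]1O | intermediate
20 | (3aR,4R,5R,6aS)-4-[(E)-2-(2-pentyl-1,3-dioxolan-2-yl)ethenyl]hexahydro-2H-cyclopenta[b]furan-2,5-diol (lactol anomers) | CCCCCC2(OCCO2)/C=C/[C@@H]1[C@@H](CC(O)O3)[C@@H]3C[C@H]1O | intermediate
21 | (3aR,4R,5R,6aS)-5-hydroxy-4-[(E)-2-(2-pentyl-1,3-dioxolan-2-yl)ethenyl]hexahydro-2H-cyclopenta[b]furan-2-one | CCCCCC2(OCCO2)/C=C/[C@@H]1[C@@H](CC(=O)O3)[C@@H]3C[C@H]1O | intermediate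
22 | (4-carboxybutyl)triphenylphosphonium bromide | OC(=O)CCCC[P+](c1ccccc1)(c1ccccc1)c1ccccc1.[Br-] | starting material
23 | potassium 5-(triphenylphosphoranylidene)pentanoate | [K+].[O-]C(=O)CCCC=P(c1ccccc1)(c1ccccc1)c1ccccc1 | intermediate
24 | (5Z)-7-{(1R,2R,3R,5S)-3,5-dihydroxy-2-[(E)-2-(2-pentyl-1,3-dioxolan-2-yl)ethenyl]cyclopentyl}hept-5-enoic acid | CCCCCC2(OCCO2)/C=C/[C@@H]1[C@@H](C/C=C\CCCC(=O)O)[C@@H](O)C[C@H]1O | intermediate
25 | 15-keto-PGF2α, (5Z)-7-{(1R,2R,3R,5S)-3,5-dihydroxy-2-[(E)-3-oxooct-1-enyl]cyclopentyl}hept-5-enoic acid | CCCCCC(=O)/C=C/[C@@H]1[C@@H](C/C=C\CCCC(=O)O)[C@@H](O)C[C@H]1O | target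

## Step count and least certain steps

Total: 16 steps. Longest linear sequence: 13 steps (steps 4–16 from 7; the branch through steps 1–3 and 7–16 is equally long).

**Step 9 (key step).** The conjugated ynone may turn over slowly or decompose, because the ketone and two bulky silyl ethers crowd both π-bonds. The rhodium hydride could also move the new exocyclic alkene into the ring, and a ligand working against the substrate bias would erode the 11,12-trans selectivity. The other BINAP enantiomer is tried first. The fallback takes the carbonyl out of conjugation so that the substrate is a plain carbon-tethered 1,6-enyne. Ynone 15 is reduced with NaBH4/CeCl3 in MeOH to the propargylic alcohol (6R,7Z)-1,6-bis[(tert-butyldimethylsilyl)oxy]-9-(2-pentyl-1,3-dioxolan-2-yl)non-7-en-2-yn-4-ol F1 (both C9 epimers). This is cyclised with the same cationic rhodium–BINAP catalyst to the allylic alcohol (2Z,3R,4R)-4-[(tert-butyldimethylsilyl)oxy]-2-{2-[(tert-butyldimethylsilyl)oxy]ethylidene}-3-[(E)-2-(2-pentyl-1,3-dioxolan-2-yl)ethenyl]cyclopentan-1-ol F2. Oxidation of the allylic alcohol with MnO2 in CH2Cl2 merges both epimers into 16, where the route resumes.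

**Step 5.** Silyl migration from O3 to the freed primary oxygen, or relactonisation to 8 on concentration, could take place because the product is a 1,2-diol monosilyl ether with an acyl group placed for ring closure. The fallback changes the order of events so that no alkoxide ever sits next to the silyl ether. Lactone 7 is opened unprotected with MeNH(OMe)·HCl/AlMe3 to (3R)-3,4-dihydroxy-N-methoxy-N-methylbutanamide F3. Both hydroxyls are silylated with TBSCl/imidazole to (3R)-3,4-bis[(tert-butyldimethylsilyl)oxy]-N-methoxy-N-methylbutanamide F4. The primary silyl ether is then cleaved selectively with HF·pyridine in pyridine/THF at 0 °C to give 9.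

**Step 8.** Loss of the C11 silyloxy group by E1cB elimination from the amide enolate, addition of the liberated amine to the ynone, or propargyl-to-allenyl isomerisation could compete, because the acetylide is basic and the amide reacts slowly at low temperature. The fallback forms C8–C9 at the aldehyde level. Amide 12 is reduced with i-Bu2AlH in THF at −78 °C to (3R,4Z)-3-[(tert-butyldimethylsilyl)oxy]-6-(2-pentyl-1,3-dioxolan-2-yl)hex-4-enal F5. Acetylide 14 adds to F5 at −78 °C to give the propargylic alcohol F1, and Dess–Martin oxidation returns to 15. F1 can equally be sent straight into the fallback for step 9.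

**Step 13.** The acetic acid released by the oxidant could open the allylic ketal, and the 11-hydroxyl could be over-oxidised, because three free hydroxyls and an acid-labile group are present together. Solid NaHCO3 is the first remedy. The fallback masks the ring diol and runs the Wittig reaction on a free aldehyde instead of a lactol. Triol 19 and butylboronic acid in CH2Cl2 over MgSO4 give the cyclic 9,11-butylboronate of 19 F6, which leaves only the primary alcohol free. Dess–Martin oxidation gives the boronate aldehyde F7, and ylide 23 converts it into the 9,11-butylboronate of 24 F8. The boronate is hydrolysed during aqueous work-up, and the route is rejoined at 24.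

## Further compounds

F1 | step 9 | (6R,7Z)-1,6-bis[(tert-butyldimethylsilyl)oxy]-9-(2-pentyl-1,3-dioxolan-2-yl)non-7-en-2-yn-4-ol (C4 epimers) | CC(C)(C)[Si](C)(C)OCC#CC(O)C[C@@H](O[Si](C)(C)C(C)(C)C)/C=C\CC1(CCCCC)OCCO1
F2 | step 9 | (2Z,3R,4R)-4-[(tert-butyldimethylsilyl)oxy]-2-{2-[(tert-butyldimethylsilyl)oxy]ethylidene}-3-[(E)-2-(2-pentyl-1,3-dioxolan-2-yl)ethenyl]cyclopentan-1-ol (C1 epimers) | CCCCCC2(OCCO2)/C=C/[C@@H]1/C(=C/CO[Si](C)(C)C(C)(C)C)C(O)C[C@H]1O[Si](C)(C)C(C)(C)C
F3 | step 5 | (3R)-3,4-dihydroxy-N-methoxy-N-methylbutanamide | CON(C)C(=O)C[C@@H](O)CO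
F4 | step 5 | (3R)-3,4-bis[(tert-butyldimethylsilyl)oxy]-N-methoxy-N-methylbutanamide | CON(C)C(=O)C[C@@H](O[Si](C)(C)C(C)(C)C)CO[Si](C)(C)C(C)(C)C
F5 | step 8 | (3R,4Z)-3-[(tert-butyldimethylsilyl)oxy]-6-(2-pentyl-1,3-dioxolan-2-yl)hex-4-enal | O=CC[C@@H](O[Si](C)(C)C(C)(C)C)/C=C\CC1(CCCCC)OCCO1
F6 | step 13 | cyclic 9,11-butylboronate of triol 19 | CCCCCC2(OCCO2)/C=C/[C@@H]1[C@@H](CCO)[C@@H]3C[C@H]1OB(CCCC)O3
F7 | step 13 | cyclic 9,11-butylboronate of the C6 aldehyde | CCCCCC2(OCCO2)/C=C/[C@@H]1[C@@H](CC=O)[C@@H]3C[C@H]1OB(CCCC)O3
F8 | step 13 | cyclic 9,11-butylboronate of acid 24 | CCCCCC2(OCCO2)/C=C/[C@@H]1[C@@H](C/C=C\CCCC(=O)O)[C@@H]3C[C@H]1OB(CCCC)O3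
A1 | alternative 1 | (3aR,6aS)-2-hydroxy-3,3a,6,6a-tetrahydro-2H-cyclopenta[b]furan-5-carbaldehyde (lactol anomers) | O=CC1=C[C@H]2CC(O)O[C@H]2C1
A2 | alternative 1 | succinaldehyde | O=CCCC=O
A3 | alternative 2 | cyclopentane-fused isoxazoline with C11 tert-butyldimethylsilyl ether and C13 4-methoxybenzyl ether | COc1ccc(COC[C@@H]2[C@H]3CON=C3C[C@H]2O[Si](C)(C)C(C)(C)C)cc1
A4 | alternative 3 | 4-hydroxy-2-{2-[(4-methoxybenzyl)oxy]ethyl}-3-nitrocyclopentane-1-carbaldehyde (all-trans isomer) | O=C[C@@H]1[C@@H](CCOCc2ccc(OC)cc2)[C@H]([N+](=O)[O-])[C@@H](O)C1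
A5 | alternative 3 | (E)-1-methoxy-4-{[(4-nitrobut-3-en-1-yl)oxy]methyl}benzene | COc1ccc(COCC/C=C/[N+](=O)[O-])cc1
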